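The data come from a simulation from invented constants, and the scatter is random.

The amounts come first: by 9.5 min the north run had turned 0.381 M of E into Q, and the north-west flask holds the same Z with an E charge of 0.120 M.

| flask | E | Z | time |
|---|---|---|---|
| north | 0.600 M | 0.0120 M |  |
| south-west | 0.600 M | 0.0240 M |  |
| north-west | 0.120 M | 0.0120 M | 9.5 min |

- north run (time / min: [Q] / M): 0.38: 0.026; 0.85: 0.036; 1.9: 0.078; 4.2: 0.180; 9.5: 0.381
- south-west run (time / min: [Q] / M): 0.38: 0.040; 0.85: 0.094; 1.9: 0.196; 4.2: 0.422; 9.5: 0.592

(each reading ± 0.006 M)

- how the opening rate goes with [Z] round the charge of the north run: the exponent of the rate at two percent of E gone to Q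
- Q in the north-west run at 9.5 min, as a share of the E charged

- Overall: E -> Q, with Z as catalyst.
- Constant volume, constant temperature.
- Readings of a species count what is bound in complexes too.
- An order is taken over about fifteen percent of the charge, up and down.

We fold this into one ratio, the clearing number, which is the Q a given Z makes in the asked time divided by the E that flask must clear:

clearing number = 0.381 M / 0.120 M = 3.18

On a first pass, then, we estimate that at the pace of the north run the north-west charge takes 2.99 min to clear. But one number assumes that the rate of a full flask lasts to the end, so we go round again with the tail of the south-west run, where the unconverted amount reads 0.178 M at 4.2 min and 0.00800 M at 9.5 min, with the scatter of the readings on it. That gives a rough reading of a first-order constant, 0.585 min⁻¹, for the south-west run. The Q of the two runs at 4.2 min reads in the ratio 2.34, so the Z of the north-west flask gets 0.250 min⁻¹. Running the whole north-west flask on that tail gives: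

Q share = 90.7%

We commit to a share above that figure, which puts the tail constant on the whole flask, and the same ratio gives an exponent of 1.23, which is a mean over the step in Z and not the local exponent asked.

The forecast says 99% (93% to 100%), since “conversion should be essentially complete”, and an exponent of 1.35 (1.2 to 1.55), higher than ours.

The simulation gives 98.3% and an exponent of 1.6.

    Z + E ⇌ ZE, settled at all times (12.50 L mol⁻¹)
    ZE → Q + Z (6.360 min⁻¹)
    Z + Xa → Ja

The exponent is raised by the step from Z and Xa to Ja, standing at 1.6 with it and 1.0 without. With 0.00425 M of Z taken at once, the south-west run keeps 2.55 times the working Z of the north run, against a rate ratio of 2.5. That step is not the reason for the high north-west share: the share is 98.3% with the step and 99.9% without, at a clearing number of 3.18. The south-west run, with a clearing number of 1.74 from its opening rate, reads 98.7% of its charge at 9.5 min.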